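The route rests on disconnecting ring A at the C1–C10 bond. The angular methyl on quaternary C10 is read as a former exocyclic methylene on ring B, and the C3 carbinol, three bonds away, as the carbonyl of a vinyl ketone. In one operation, iron-hydride hydrogen-atom transfer to the methylene of monocycle 15 gives the tertiary C10 radical, which adds 6-endo to C1 of the enone: ring A closes, C10 becomes quaternary and the trans ring fusion is set. The precursor is a 3-methylenecyclohexanone (ring B) whose C5 carries the C4 quaternary centre with the vinyl ketone; it comes from a chelation-controlled dianionic Ireland–Claisen rearrangement.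

Key step: step 10

Remark: atom labels follow drimane numbering (C1–C10 in the decalin, C11 on C9, C12 on C8, C13 = methyl and C14 = oxygenated carbon on C4, C15 = methyl on C10) and are used for the same atoms in all earlier intermediates.

Step 1
Reactants: 1 (3-methoxyphenyl)methanol
Product: 2 (5-methoxycyclohexa-1,4-dien-1-yl)methanol
Conditions: Li, NH3 (l), THF, t-BuOH, −78 °C; then NH4Cl
Reagents that add atoms: none
Why: Birch reduction leaves the methoxy-bearing carbon (future C8) and the hydroxymethyl-bearing carbon (future C10) sp2 and protonates the future C9 and C6, which places the second alkene at C10=C5, allylic to the CH2OH group, while the benzylic C–O bond survives as its lithium alkoxide; no stereocentre is formed.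

Step 2
Reactants: 3 (4R)-4-benzyl-3-propanoyl-1,3-oxazolidin-2-one; 4 prop-2-enal (acrolein)
Product: 5 (4R)-4-benzyl-3-[(2R,3S)-3-hydroxy-2-methylpent-4-enoyl]-1,3-oxazolidin-2-one
Conditions: Bu2BOTf, i-Pr2NEt, CH2Cl2, −78 → 0 °C; 4, −78 °C; then pH 7 buffer, MeOH, H2O2, 0 °C
Reagents that add atoms: none
Why: Evans syn-aldol reaction, in which the Z-boron enolate adds to acrolein through a closed Zimmerman–Traxler transition state on the face away from the benzyl group and so sets the (3S) carbinol centre (the future C3, kept only as a control element) and the (2R) centre.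

Step 3
Reactants: 2 (5-methoxycyclohexa-1,4-dien-1-yl)methanol; 5 (4R)-4-benzyl-3-[(2R,3S)-3-hydroxy-2-methylpent-4-enoyl]-1,3-oxazolidin-2-one
Product: 6 (5-methoxycyclohexa-1,4-dien-1-yl)methyl (2R,3S)-3-hydroxy-2-methylpent-4-enoate
Conditions: 2 (2 equiv), n-BuLi (1.5 equiv), THF, −20 °C; then 5, −20 → 0 °C; NH4Cl
Reagents that add atoms: none
Why: Alkoxide transesterification of an N-acyl oxazolidinone, in which the lithium alkoxide of 2 attacks the exocyclic imide carbonyl and releases the auxiliary while both stereocentres stay untouched.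

Step 4
Reactants: 6 (5-methoxycyclohexa-1,4-dien-1-yl)methyl (2R,3S)-3-hydroxy-2-methylpent-4-enoate
Product: 9 (4S)-4-[(2R,3S)-1,3-dihydroxy-2-methylpent-4-en-2-yl]-3-methylidenecyclohexan-1-one, via hydroxy acid dilithium salt 7 (not isolated), via enol ether diol 8 (not isolated)
Conditions: LiN(i-Pr)2 (2.2 equiv), THF, −78 → 50 °C; then LiAlH4, 0 °C → reflux; aq. potassium sodium tartrate; then aq. oxalic acid, THF, 0 °C
Reagents that add atoms: water (O)
Why: Dianionic Ireland–Claisen rearrangement of a β-hydroxy ester, then hydride reduction and enol ether hydrolysis: the lithium chelate between the enolate oxygen and the C3 alkoxide fixes the enolate geometry (C3 cis to the enolate oxygen) and directs the allyl terminus C5 anti to the vinyl group, the chair transition state with ring carbon C6 equatorial should then give (4S) and (5S) together with the exocyclic C10=CH2, LiAlH4 reduces the carboxylate to C14H2OH and mild acid frees the C8 ketone without moving the alkene.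

Step 5
Reactants: 9 (4S)-4-[(2R,3S)-1,3-dihydroxy-2-methylpent-4-en-2-yl]-3-methylidenecyclohexan-1-one
Product: 10 (4S)-4-[(4S,5R)-4-ethenyl-2,2,5-trimethyl-1,3-dioxan-5-yl]-3-methylidenecyclohexan-1-one
Conditions: Me2C(OMe)2, PPTS, CH2Cl2, rt
Reagents that add atoms: 2,2-dimethoxypropane (COC(C)(C)OC)
Why: Acetonide formation (acid-catalysed transacetalisation) masks the 1,3-diol as a 1,3-dioxane that is inert to the amide base of the next step; no stereocentre changes.

Step 6
Reactants: 10 (4S)-4-[(4S,5R)-4-ethenyl-2,2,5-trimethyl-1,3-dioxan-5-yl]-3-methylidenecyclohexan-1-one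
Product: 12 (2R,4S)-4-[(4S,5R)-4-ethenyl-2,2,5-trimethyl-1,3-dioxan-5-yl]-3-methylidene-2-({[tri(propan-2-yl)silyl]oxy}methyl)cyclohexan-1-one, via trans silyl ether 11 (not isolated)
Conditions: LiN(i-Pr)2 (1.05 equiv), THF, −78 °C; i-Pr3SiOCH2Cl, −78 → −40 °C; then LiN(i-Pr)2 (0.95 equiv), −78 → 0 °C; AcOH, THF, −78 °C
Reagents that add atoms: (triisopropylsiloxy)methyl chloride (ClCO[Si](C(C)C)(C(C)C)C(C)C)
Why: Enolate alkylation followed by kinetic protonation: the base removes the doubly activated C9 proton (α to C8=O and allylic to C10=CH2), the dienolate is alkylated at its α-carbon anti to the pseudoaxial C5 substituent to give trans ketone 11, and re-enolisation to the same conjugated dienolate followed by α-protonation from that same open face should invert C9 to the cis (9R) ketone 12.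

Step 7
Reactants: 12 (2R,4S)-4-[(4S,5R)-4-ethenyl-2,2,5-trimethyl-1,3-dioxan-5-yl]-3-methylidene-2-({[tri(propan-2-yl)silyl]oxy}methyl)cyclohexan-1-one
Product: 13 (2R,4S)-4-[(2R,3S)-1,3-dihydroxy-2-methylpent-4-en-2-yl]-3-methylidene-2-({[tri(propan-2-yl)silyl]oxy}methyl)cyclohexan-1-one
Conditions: AcOH/H2O (4:1), 40 °C
Reagents that add atoms: none
Why: Acid hydrolysis of the acetonide frees the diol, while the primary silyl ether and the β,γ-unsaturated ketone should survive these mild conditions; no stereocentre changes.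

Step 8
Reactants: 13 (2R,4S)-4-[(2R,3S)-1,3-dihydroxy-2-methylpent-4-en-2-yl]-3-methylidene-2-({[tri(propan-2-yl)silyl]oxy}methyl)cyclohexan-1-one
Product: 14 (2R,3S)-3-hydroxy-2-methyl-2-[(1S,3R)-2-methylidene-4-oxo-3-({[tri(propan-2-yl)silyl]oxy}methyl)cyclohexyl]pent-4-en-1-yl acetate
Conditions: AcCl, 2,4,6-collidine, CH2Cl2, −78 °C
Reagents that add atoms: acetyl chloride (CC(=O)Cl)
Why: Selective acylation, in which acetyl chloride with collidine at low temperature acetylates the primary C14 hydroxyl much faster than the hindered secondary allylic C3 hydroxyl.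

Step 9
Reactants: 14 (2R,3S)-3-hydroxy-2-methyl-2-[(1S,3R)-2-methylidene-4-oxo-3-({[tri(propan-2-yl)silyl]oxy}methyl)cyclohexyl]pent-4-en-1-yl acetate
Product: 15 (2R)-2-methyl-2-[(1S,3R)-2-methylidene-4-oxo-3-({[tri(propan-2-yl)silyl]oxy}methyl)cyclohexyl]-3-oxopent-4-en-1-yl acetate
Conditions: Dess–Martin periodinane, CH2Cl2, 0 °C → rt
Reagents that add atoms: none
Why: Dess–Martin oxidation of the secondary allylic alcohol gives the vinyl ketone under non-basic conditions, which removes the auxiliary C3 stereocentre and installs the radical acceptor.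

Step 10
Reactants: 15 (2R)-2-methyl-2-[(1S,3R)-2-methylidene-4-oxo-3-({[tri(propan-2-yl)silyl]oxy}methyl)cyclohexyl]-3-oxopent-4-en-1-yl acetate
Product: 16 (4R,5S,9R,10R)-14-acetoxy-11-{[tri(propan-2-yl)silyl]oxy}-12-nordrimane-3,8-dione (trans-decalin)
Conditions: Fe(acac)3 (30 mol %), PhSiH3, EtOH/(CH2OH)2, 60 °C
Reagents that add atoms: none
Why: Fe(acac)3 and PhSiH3 form an iron hydride that transfers a hydrogen atom to the terminal carbon of the C10=CH2 alkene, so that C15 becomes the angular methyl and a nucleophilic tertiary radical sits on C10; this radical adds to C1, the β-carbon of the vinyl ketone, and the α-keto radical at C2 is then reduced and protonated. The closest known reaction type is the iron-catalysed reductive olefin coupling (hydrogen-atom-transfer Giese reaction) in its intramolecular form, and the closure mirrors the second ring closure of a radical polyene cyclisation. Ring A closes in the 6-endo-trig mode. The one new stereocentre, C10, is set by a chair-like transition state on the ring B chair in which the C5 side chain and the C9 substituent stay equatorial and the new C10–C1 bond forms equatorially, which should put the methyl axial and anti to H5 (trans-decalin, 10R). The step needs hydrogen-atom transfer to the electron-rich 1,1-disubstituted alkene in preference to the electron-poor enone, and attack at C1 in preference to 5-exo attack at C2; the first follows from the electronic difference between the two alkenes and the second from the polarity match between the tertiary alkyl radical and the enone β-carbon.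

Step 11
Reactants: 16 (4R,5S,9R,10R)-14-acetoxy-11-{[tri(propan-2-yl)silyl]oxy}-12-nordrimane-3,8-dione
Product: 17 (4R,5S,9R,10R)-14-acetoxy-11-{[tri(propan-2-yl)silyl]oxy}drim-8(12)-en-3-one
Conditions: Zn, CH2Br2, TiCl4, THF/CH2Cl2, 0 °C → rt
Reagents that add atoms: dibromomethane (BrCBr)
Why: Takai–Lombardo methylenation, in which the non-basic zinc–titanium methylene reagent should convert the more accessible C8 ketone into the exocyclic alkene and leave the neopentyl C3 ketone, the acetate and the configuration at C9 untouched.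

Step 12
Reactants: 17 (4R,5S,9R,10R)-14-acetoxy-11-{[tri(propan-2-yl)silyl]oxy}drim-8(12)-en-3-one
Product: 18 (4R,5S,9R,10R)-14-acetoxy-11-hydroxydrim-8(12)-en-3-one
Conditions: HF·pyridine, THF/pyridine, 0 °C → rt
Reagents that add atoms: none
Why: Fluoride-mediated desilylation with buffered HF·pyridine removes the primary silyl ether without touching the acetate, the ketone or the exocyclic alkene.

Step 13
Reactants: 18 (4R,5S,9R,10R)-14-acetoxy-11-hydroxydrim-8(12)-en-3-one; 19 7-hydroxy-2H-chromen-2-one (umbelliferone)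
Product: 20 (4R,5S,9R,10R)-14-acetoxy-11-[(2-oxo-2H-chromen-7-yl)oxy]drim-8(12)-en-3-one
Conditions: PPh3, DIAD, THF, 0 °C → rt
Reagents that add atoms: none
Why: Mitsunobu etherification, in which the primary C11 alcohol is activated as its oxyphosphonium salt and displaced by the phenoxide of 19 (SN2 at CH2, no stereocentre involved).

Step 14
Reactants: 20 (4R,5S,9R,10R)-14-acetoxy-11-[(2-oxo-2H-chromen-7-yl)oxy]drim-8(12)-en-3-one
Product: 21 (3R,4R,5S,9R,10R)-14-acetoxy-3-hydroxy-11-[(2-oxo-2H-chromen-7-yl)oxy]drim-8(12)-ene (CNP0271943.1)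
Conditions: NaBH4, MeOH/THF, −20 °C
Reagents that add atoms: none
Why: Hydride reduction of a hindered cyclohexanone, in which NaBH4 attacks C3 along the axial trajectory on the face opposite to the axial C14 and C15 groups and should give the equatorial (3R) alcohol, while the acetate and the coumarin lactone are not reduced at low temperature.

Compound list
1 | (3-methoxyphenyl)methanol | COc1cccc(CO)c1 | starting material
2 | (5-methoxycyclohexa-1,4-dien-1-yl)methanol | COC1=CCC=C(CO)C1 | intermediate
3 | (4R)-4-benzyl-3-propanoyl-1,3-oxazolidin-2-one | CCC(=O)N1[C@H](Cc2ccccc2)COC1=O | starting material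
4 | prop-2-enal (acrolein) | C=CC=O | starting material
5 | (4R)-4-benzyl-3-[(2R,3S)-3-hydroxy-2-methylpent-4-enoyl]-1,3-oxazolidin-2-one | C=C[C@H](O)[C@@H](C)C(=O)N1[C@H](Cc2ccccc2)COC1=O | intermediate
6 | (5-methoxycyclohexa-1,4-dien-1-yl)methyl (2R,3S)-3-hydroxy-2-methylpent-4-enoate | C=C[C@H](O)[C@@H](C)C(=O)OCC1=CCC=C(OC)C1 | intermediate
7 | (2S,3S)-3-hydroxy-2-[(1S)-4-methoxy-6-methylidenecyclohex-3-en-1-yl]-2-methylpent-4-enoic acid (present as its dilithium salt) | COC1=CC[C@H]([C@](C)(C(=O)O)[C@@H](O)C=C)C(=C)C1 | intermediate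
8 | (2R,3S)-2-[(1S)-4-methoxy-6-methylidenecyclohex-3-en-1-yl]-2-methylpent-4-ene-1,3-diol | COC1=CC[C@H]([C@](C)(CO)[C@@H](O)C=C)C(=C)C1 | intermediate
9 | (4S)-4-[(2R,3S)-1,3-dihydroxy-2-methylpent-4-en-2-yl]-3-methylidenecyclohexan-1-one | O=C1CC[C@H]([C@](C)(CO)[C@@H](O)C=C)C(=C)C1 | intermediate
10 | (4S)-4-[(4S,5R)-4-ethenyl-2,2,5-trimethyl-1,3-dioxan-5-yl]-3-methylidenecyclohexan-1-one | O=C1CC[C@H]([C@]2(C)COC(C)(C)O[C@H]2C=C)C(=C)C1 | intermediate
11 | (2S,4S)-4-[(4S,5R)-4-ethenyl-2,2,5-trimethyl-1,3-dioxan-5-yl]-3-methylidene-2-({[tri(propan-2-yl)silyl]oxy}methyl)cyclohexan-1-one (C11 trans to the C5 substituent) | O=C1CC[C@H]([C@]2(C)COC(C)(C)O[C@H]2C=C)C(=C)[C@H]1CO[Si](C(C)C)(C(C)C)C(C)C | intermediate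
12 | (2R,4S)-4-[(4S,5R)-4-ethenyl-2,2,5-trimethyl-1,3-dioxan-5-yl]-3-methylidene-2-({[tri(propan-2-yl)silyl]oxy}methyl)cyclohexan-1-one (C11 cis to the C5 substituent) | O=C1CC[C@H]([C@]2(C)COC(C)(C)O[C@H]2C=C)C(=C)[C@@H]1CO[Si](C(C)C)(C(C)C)C(C)C | intermediate
13 | (2R,4S)-4-[(2R,3S)-1,3-dihydroxy-2-methylpent-4-en-2-yl]-3-methylidene-2-({[tri(propan-2-yl)silyl]oxy}methyl)cyclohexan-1-one | O=C1CC[C@H]([C@](C)(CO)[C@@H](O)C=C)C(=C)[C@@H]1CO[Si](C(C)C)(C(C)C)C(C)C | intermediate
14 | (2R,3S)-3-hydroxy-2-methyl-2-[(1S,3R)-2-methylidene-4-oxo-3-({[tri(propan-2-yl)silyl]oxy}methyl)cyclohexyl]pent-4-en-1-yl acetate | O=C1CC[C@H]([C@](C)(COC(C)=O)[C@@H](O)C=C)C(=C)[C@@H]1CO[Si](C(C)C)(C(C)C)C(C)C | intermediate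
15 | (2R)-2-methyl-2-[(1S,3R)-2-methylidene-4-oxo-3-({[tri(propan-2-yl)silyl]oxy}methyl)cyclohexyl]-3-oxopent-4-en-1-yl acetate | O=C1CC[C@H]([C@](C)(COC(C)=O)C(=O)C=C)C(=C)[C@@H]1CO[Si](C(C)C)(C(C)C)C(C)C | intermediate
16 | (4R,5S,9R,10R)-14-acetoxy-11-{[tri(propan-2-yl)silyl]oxy}-12-nordrimane-3,8-dione (trans-decalin; C15, C14 and C11 on one face, H5 and H9 on the other) | O=C1CC[C@@H]2[C@](C)(COC(C)=O)C(=O)CC[C@@]2(C)[C@@H]1CO[Si](C(C)C)(C(C)C)C(C)C | intermediate
17 | (4R,5S,9R,10R)-14-acetoxy-11-{[tri(propan-2-yl)silyl]oxy}drim-8(12)-en-3-one | C=C1CC[C@@H]2[C@](C)(COC(C)=O)C(=O)CC[C@@]2(C)[C@@H]1CO[Si](C(C)C)(C(C)C)C(C)C | intermediate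
18 | (4R,5S,9R,10R)-14-acetoxy-11-hydroxydrim-8(12)-en-3-one | C=C1CC[C@@H]2[C@](C)(COC(C)=O)C(=O)CC[C@@]2(C)[C@@H]1CO | intermediate
19 | 7-hydroxy-2H-chromen-2-one (umbelliferone) | Oc1ccc2ccc(=O)oc2c1 | starting material
20 | (4R,5S,9R,10R)-14-acetoxy-11-[(2-oxo-2H-chromen-7-yl)oxy]drim-8(12)-en-3-one | C=C1CC[C@@H]2[C@](C)(COC(C)=O)C(=O)CC[C@@]2(C)[C@@H]1COc1ccc2ccc(=O)oc2c1 | intermediate
21 | (3R,4R,5S,9R,10R)-14-acetoxy-3-hydroxy-11-[(2-oxo-2H-chromen-7-yl)oxy]drim-8(12)-ene | C=C1CC[C@@H]2[C@](C)(COC(C)=O)[C@H](O)CC[C@@]2(C)[C@@H]1COc1ccc2ccc(=O)oc2c1 | target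

Total step count: 14. Longest linear sequence: 13 steps (from 1 through steps 1 and 3–14, or from 3 through steps 2–14).

Steps most likely to fail

Step 10. The C10 radical may take up a second hydrogen atom (plain hydrogenation of the methylene), the vinyl ketone may be reduced or oligomerise before ring closure, or the ring fusion may form with low selectivity. The fallback sets out from 14 and comes back at 16. m-CPBA (CH2Cl2, 0 °C) should epoxidise the electron-rich 1,1-disubstituted alkene of 14 to the C10–C15 spiro-epoxide F1 (either configuration at C10 serves). Dess–Martin oxidation then gives the epoxy vinyl ketone F2. Cp2TiCl (from Cp2TiCl2 and Zn, THF, rt) opens the epoxide homolytically at the tertiary carbon (Nugent–RajanBabu reaction), and the resulting C10 radical closes ring A by the same 6-endo conjugate addition to give the 15-hydroxy decalindione F3. O-Phenyl chlorothionoformate/pyridine converts it into the thionocarbonate F4, and Bu3SnH/AIBN in toluene at 110 °C (Barton–McCombie deoxygenation) turns C15 into the methyl group of 16.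

Step 6. The dienolate may be alkylated on oxygen or at the exocyclic carbon C15, the exocyclic alkene may move into conjugation with C8=O during the second enolisation, or the inversion at C9 may stay incomplete. The fallback sets out from 10 and comes back at 12. LiN(i-Pr)2 followed by monomeric formaldehyde (aldol addition, which can only form the C–C bond) gives the hydroxymethyl ketone F5. i-Pr3SiCl/imidazole gives the trans silyl ether 11, which is isolated here. Me3SiOTf/Et3N gives the conjugated trimethylsilyl dienol ether F6 with fixed regiochemistry. MeLi in THF at −78 °C regenerates the lithium dienolate, and kinetic protonation with AcOH gives 12.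

Step 4. The mono-alkoxide may undergo retro-aldol cleavage before the second deprotonation, the hindered tetrasubstituted enolate may eliminate or rearrange slowly, and the facial control may erode. The fallback sets out from 6 and comes back at 9. MeOCH2Cl/i-Pr2NEt gives the methoxymethyl ether F7. LiN(i-Pr)2 in THF at −78 °C followed by Me3SiCl gives the silyl ketene acetal of the lithium-chelated enolate, which rearranges at rt (classical Ireland–Claisen rearrangement), and LiAlH4 added to the crude silyl ester gives the primary alcohol F8. 2 M HCl in THF removes the methoxymethyl group and hydrolyses the enol ether to 9; any C4/C5 diastereomers are separated at that stage.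

Further compounds
F1 | step 10 | C10–C15 spiro-epoxide of 14 (either configuration at C10) | O=C1CC[C@H]([C@](C)(COC(C)=O)[C@@H](O)C=C)C2(CO2)[C@@H]1CO[Si](C(C)C)(C(C)C)C(C)C
F2 | step 10 | C10–C15 spiro-epoxide of 15 (either configuration at C10) | O=C1CC[C@H]([C@](C)(COC(C)=O)C(=O)C=C)C2(CO2)[C@@H]1CO[Si](C(C)C)(C(C)C)C(C)C
F3 | step 10 | 15-hydroxy derivative of 16 | O=C1CC[C@@H]2[C@](C)(COC(C)=O)C(=O)CC[C@@]2(CO)[C@@H]1CO[Si](C(C)C)(C(C)C)C(C)C
F4 | step 10 | 15-O-(phenoxycarbonothioyl) derivative of F3 | O=C1CC[C@@H]2[C@](C)(COC(C)=O)C(=O)CC[C@@]2(COC(=S)Oc3ccccc3)[C@@H]1CO[Si](C(C)C)(C(C)C)C(C)C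
F5 | step 6 | (2S,4S)-4-[(4S,5R)-4-ethenyl-2,2,5-trimethyl-1,3-dioxan-5-yl]-2-(hydroxymethyl)-3-methylidenecyclohexan-1-one | O=C1CC[C@H]([C@]2(C)COC(C)(C)O[C@H]2C=C)C(=C)[C@H]1CO
F6 | step 6 | trimethylsilyl dienol ether of 11 (C8–OSiMe3, C8=C9, C10=CH2) | C[Si](C)(C)OC1=C(CO[Si](C(C)C)(C(C)C)C(C)C)C(=C)[C@@H]([C@]2(C)COC(C)(C)O[C@H]2C=C)CC1
F7 | step 4 | 3-O-methoxymethyl ether of 6 | C=C[C@H](OCOC)[C@@H](C)C(=O)OCC1=CCC=C(OC)C1
F8 | step 4 | 3-O-methoxymethyl ether of 8 | COC1=CC[C@H]([C@](C)(CO)[C@@H](OCOC)C=C)C(=C)C1
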